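## Retrosynthetic overview

1. The target is taken back through C10 acetylation, hydroxyl-directed epoxidation of C8=C9, C6 esterification and isopropyl addition to a C4 ketone; the C6 oxygen and the C5 hydrogen come from conjugate borylation/oxidation of an enone.
2. Key disconnection: the C5–C6 bond, made as the C5=C6 double bond of a bicyclic dienone by ring-closing metathesis that closes the seven-membered ring onto a finished cyclopentanone.
3. Enabling feature: C4 (carbinol carbon of the five-membered ring), C5 (ring-fusion CH) and C6 (acyloxy carbon of the seven-membered ring) form a 1,3-dioxygenated triad. With C4 as a ketone, C5–C6 is the α,β-bond of an α-alkylidenecyclopentanone inside the seven-membered ring.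
4. The metathesis precursor comes from a Nozaki–Hiyama–Kishi coupling (C9–C10) of a (Z)-iodo diene with a cyclopentanone aldehyde. Its quaternary C1 is set by asymmetric conjugate addition to 3-methylcyclopent-2-en-1-one, the enolate being trapped as a Mannich base (latent C5 methylene).
5. Ring order: five-membered ring (from the starting enone), seven-membered ring (step 9), oxirane (step 14).

Key step: step 9

Remark on the chemistry: locants C1–C10 in names and comments are C1 (methyl-bearing ring-fusion carbon), C2, C3, C4 (isopropyl carbinol carbon), C5 (ring-fusion CH), then C6–C10 around the seven-membered ring (C6 ester, C8 methyl, C10 acetate); α is the face opposite to the C1 methyl group.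

## Route

Step 1
Reactants: 1 prop-2-yn-1-ol
Product: 3 (2Z)-3-iodo-2-methylprop-2-en-1-ol, via cyclic alkenylmagnesium alkoxide 2 (not isolated)
Conditions: MeMgBr (2.2 equiv), CuI (10 mol %), THF, −10 °C to rt; then I2, −30 °C
Reagents that add atoms: methylmagnesium bromide C[Mg]Br; iodine II
Why: Copper-catalysed carbomagnesiation of the propargylic alkoxide should proceed anti under magnesium–alkoxide chelation (methyl to C2, magnesium to C3 cis to the CH2O arm), and iodinolysis of the C–Mg bond with retention should give the (Z)-iodide.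

Step 2
Reactants: 3 (2Z)-3-iodo-2-methylprop-2-en-1-ol
Product: 4 (1Z)-3-bromo-1-iodo-2-methylprop-1-ene
Conditions: CBr4, PPh3, CH2Cl2, 0 °C
Reagents that add atoms: carbon tetrabromide BrC(Br)(Br)Br
Why: Appel reaction, an SN2 displacement at the primary allylic carbon that should leave the olefin geometry untouched.

Step 3
Reactants: 4 (1Z)-3-bromo-1-iodo-2-methylprop-1-ene
Product: 5 (1Z)-1-iodo-2-methylpenta-1,4-diene
Conditions: CH2=CHMgBr, CuI (5 mol %), THF, −40 °C
Reagents that add atoms: vinylmagnesium bromide C=C[Mg]Br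
Why: Copper-catalysed allyl–vinyl cross-coupling; the primary allylic bromide should react far faster than the alkenyl iodide at low temperature, and the iodine-bearing γ-carbon disfavours SN2′ attack.

Step 4
Reactants: 6 3-methylcyclopent-2-en-1-one
Product: 8 (3R)-2-[(dimethylamino)methyl]-3-ethenyl-3-methylcyclopentan-1-one (C2 epimers), via dimethylaluminium enolate 7 (not isolated)
Conditions: CH2=CHAlMe2 (preformed), Cu(OTf)2 (5 mol %), chiral N-heterocyclic carbene ligand (6 mol %), Et2O, −30 °C; then MeLi; then CH2=NMe2+ I−, THF, −78 °C to rt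
Reagents that add atoms: dimethyl(vinyl)aluminium C=C[Al](C)C; dimethyl(methylidene)ammonium iodide C=[N+](C)C.[I-]
Why: Copper-catalysed asymmetric conjugate addition of an alkenylaluminium reagent to a β-substituted cyclic enone should set the quaternary C1 under ligand control, and Mannich trapping of the regiodefined enolate places the latent methylene at C5 only.

Step 5
Reactants: 8 (3R)-2-[(dimethylamino)methyl]-3-ethenyl-3-methylcyclopentan-1-one
Product: 9 (1S)-2-[(dimethylamino)methyl]-1-methyl-3-oxocyclopentane-1-carbaldehyde (C2 epimers)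
Conditions: O3, CF3CO2H (1.1 equiv), CH2Cl2/MeOH, −78 °C; then Me2S; aq. NaHCO3
Reagents that add atoms: ozone [O-][O+]=O
Why: Ozonolysis of the only C=C bond, with the amine protected as its ammonium salt, should give the non-enolisable C10 aldehyde without touching C1.

Step 6
Reactants: 9 (1S)-2-[(dimethylamino)methyl]-1-methyl-3-oxocyclopentane-1-carbaldehyde; 5 (1Z)-1-iodo-2-methylpenta-1,4-diene
Product: 10 (3S)-2-[(dimethylamino)methyl]-3-[(1R,2Z)-1-hydroxy-3-methylhexa-2,5-dien-1-yl]-3-methylcyclopentan-1-one (C2 epimers)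
Conditions: CrCl2 (3 equiv), NiCl2 (5 mol %), chiral oxazoline sulfonamide ligand (3.3 equiv), Et3N, THF, rt; aq. work-up
Reagents that add atoms: none
Why: Nozaki–Hiyama–Kishi coupling (zerovalent nickel inserts into the C–I bond, the alkenyl group passes to trivalent chromium and adds to the aldehyde in preference to the ketone) should keep the (Z) geometry, the chiral chromium complex selecting the aldehyde face that gives the 10α-alcohol.

Step 7
Reactants: 10 allylic alcohol
Product: 11 (3S)-3-[(1R,2Z)-1-{[tert-butyl(dimethyl)silyl]oxy}-3-methylhexa-2,5-dien-1-yl]-2-[(dimethylamino)methyl]-3-methylcyclopentan-1-one (C2 epimers)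
Conditions: TBSOTf, 2,6-lutidine, CH2Cl2, −78 °C
Reagents that add atoms: tert-butyldimethylsilyl trifluoromethanesulfonate CC(C)(C)[Si](C)(C)OS(=O)(=O)C(F)(F)F
Why: Silylation of the only hydroxyl group masks C10–OH until the directed epoxidation.

Step 8
Reactants: 11 silyl ether Mannich base
Product: 13 (3S)-3-[(1R,2Z)-1-{[tert-butyl(dimethyl)silyl]oxy}-3-methylhexa-2,5-dien-1-yl]-3-methyl-2-methylidenecyclopentan-1-one, via trimethylammonium iodide 12 (not isolated)
Conditions: MeI, Et2O, rt; then aq. NaHCO3, CH2Cl2, rt
Reagents that add atoms: none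
Why: Quaternisation of the Mannich base followed by E1cB (Hofmann-type) loss of trimethylamine should unveil the exocyclic enone olefin at C5, the only position carrying the ammonium group.

Step 9
Reactants: 13 α-methylene ketone triene
Product: 14 (3aS,4R)-4-{[tert-butyl(dimethyl)silyl]oxy}-3a,6-dimethyl-3,3a,4,7-tetrahydroazulen-1(2H)-one
Conditions: second-generation Hoveyda–Grubbs catalyst (10 mol %), 1,4-benzoquinone (20 mol %), toluene (0.005 M), 80 °C
Reagents that add atoms: none
Why: Ring-closing olefin metathesis: the ruthenium alkylidene loads onto the monosubstituted terminal olefin, engages the 1,1-disubstituted enone olefin through a metallacyclobutane and expels ethene, forming the C5=C6 bond. The closest known reaction type is ring-closing metathesis of α-methylene ketones with a tethered monosubstituted olefin to give cyclic trisubstituted enones. The seven-membered ring closes with the new double bond endocyclic to it and exocyclic to the cyclopentanone; the (Z)-C8=C9 olefin already holds C7 and C10 cis, which should favour closure over dimerisation. No stereocentre is formed and C1 and C10 are untouched; C5 is left trigonal on purpose, so that the ring fusion is set afterwards by reagent delivery and not under the constraint of ring closure. The selectivity needed is chemoselectivity among three olefins: only the terminal vinyl group can initiate, the trisubstituted olefin is too hindered to be cleaved, and loss of ethene makes closure irreversible.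

Step 10
Reactants: 14 bicyclic dienone
Product: 16 (3aS,4R,8S,8aS)-4-{[tert-butyl(dimethyl)silyl]oxy}-8-hydroxy-3a,6-dimethyl-3,3a,4,7,8,8a-hexahydroazulen-1(2H)-one, via C6 pinacol boronate 15 (not isolated)
Conditions: B2pin2, CuCl (5 mol %), NaOt-Bu (10 mol %), chiral ferrocenyl bisphosphine (Josiphos type, 6 mol %), MeOH, THF, 0 °C to rt; then H2O2, pH 7 buffer, 0 °C
Reagents that add atoms: hydrogen peroxide OO
Why: Copper-catalysed conjugate borylation should place boron on C6 from the α face under control of the chiral bisphosphine (enantiomer matched to the substrate), the copper enolate is protonated at C5 away from the C1 methyl group (C5 stays epimerisable and the trans-fused isomer is expected to be the more stable), and C–B oxidation with retention should give the 6α-alcohol.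

Step 11
Reactants: 16 β-hydroxy ketone
Product: 17 (1R,3aS,4R,8S,8aS)-4-{[tert-butyl(dimethyl)silyl]oxy}-3a,6-dimethyl-1-(propan-2-yl)-1,2,3,3a,4,7,8,8a-octahydroazulene-1,8-diol
Conditions: i-PrMgCl (4 equiv), CeCl3 (anhydrous), THF, −78 °C
Reagents that add atoms: isopropylmagnesium chloride CC(C)[Mg]Cl
Why: Organocerium 1,2-addition suppresses enolisation, reduction and retro-aldol cleavage at low temperature, and attack on the C6-alkoxide chelate from the α face (the side of C5–H, away from the C1 methyl group) should give the 4β-hydroxy, 4α-isopropyl carbinol.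

Step 12
Reactants: 17 diol
Product: 18 (1R,3aS,4R,8S,8aS)-4-{[tert-butyl(dimethyl)silyl]oxy}-1-hydroxy-3a,6-dimethyl-1-(propan-2-yl)-1,2,3,3a,4,7,8,8a-octahydroazulen-8-yl 3-methylbutanoate
Conditions: 3-methylbutanoyl chloride, pyridine, DMAP (cat.), CH2Cl2, 0 °C
Reagents that add atoms: 3-methylbutanoyl chloride CC(C)CC(=O)Cl
Why: Acylation should take the secondary C6 hydroxyl only, the tertiary C4 hydroxyl being too hindered and C10 still silylated.

Step 13
Reactants: 18 silyl ether ester
Product: 19 (1R,3aS,4R,8S,8aS)-1,4-dihydroxy-3a,6-dimethyl-1-(propan-2-yl)-1,2,3,3a,4,7,8,8a-octahydroazulen-8-yl 3-methylbutanoate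
Conditions: HF·pyridine, pyridine, THF, 0 °C to rt
Reagents that add atoms: none
Why: Buffered fluoride desilylation frees the allylic C10 hydroxyl before the acid-sensitive epoxide exists and should not move the ester.

Step 14
Reactants: 19 allylic alcohol
Product: 20 (1S,4R,5S,6S,8R,9S,10S)-8,9-epoxy-4,10-dihydroxy ester (target lacking the acetyl group)
Conditions: VO(acac)2 (5 mol %), t-BuOOH, CH2Cl2, 0 °C to rt
Reagents that add atoms: tert-butyl hydroperoxide CC(C)(C)OO
Why: Hydroxyl-directed epoxidation, in which the pentavalent vanadium alkoxide peroxide delivers oxygen to C8=C9 on the face of the 10α-hydroxyl, should give the α-epoxide; the tertiary C4 hydroxyl has no olefin within reach.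

Step 15
Reactants: 20 epoxy alcohol
Product: 21 target, (1S,4R,5S,6S,8R,9S,10S)-10-acetoxy-8,9-epoxy-4-hydroxy-6-(3-methylbutanoyloxy) compound
Conditions: Ac2O, pyridine, DMAP (cat.), CH2Cl2, rt
Reagents that add atoms: acetic anhydride CC(=O)OC(C)=O
Why: Acetylation of the only secondary hydroxyl left; the tertiary C4 hydroxyl should stay free under these mild conditions.

## Compound list

1 | prop-2-yn-1-ol | C#CCO | starting material
2 | cyclic (Z)-alkenylmagnesium alkoxide (4-methyl-2,5-dihydro-1,2-oxamagnesole) | CC1=C[Mg]OC1 | intermediate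
3 | (2Z)-3-iodo-2-methylprop-2-en-1-ol | OC/C(C)=C\I | intermediate
4 | (1Z)-3-bromo-1-iodo-2-methylprop-1-ene | BrC/C(C)=C\I | intermediate
5 | (1Z)-1-iodo-2-methylpenta-1,4-diene | C=CC/C(C)=C\I | intermediate
6 | 3-methylcyclopent-2-en-1-one | CC1=CC(=O)CC1 | starting material
7 | dimethylaluminium enolate of (S)-3-ethenyl-3-methylcyclopentanone (enolate double bond towards the quaternary carbon) | C=C[C@@]1(C)CCC(O[Al](C)C)=C1 | intermediate
8 | (3R)-2-[(dimethylamino)methyl]-3-ethenyl-3-methylcyclopentan-1-one (C2 epimers) | C=C[C@@]1(C)CCC(=O)C1CN(C)C | intermediate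
9 | (1S)-2-[(dimethylamino)methyl]-1-methyl-3-oxocyclopentane-1-carbaldehyde (C2 epimers) | O=C[C@@]1(C)CCC(=O)C1CN(C)C | intermediate
10 | (3S)-2-[(dimethylamino)methyl]-3-[(1R,2Z)-1-hydroxy-3-methylhexa-2,5-dien-1-yl]-3-methylcyclopentan-1-one (C2 epimers) | C=CC/C(C)=C\[C@@H](O)[C@@]1(C)CCC(=O)C1CN(C)C | intermediate
11 | (3S)-3-[(1R,2Z)-1-{[tert-butyl(dimethyl)silyl]oxy}-3-methylhexa-2,5-dien-1-yl]-2-[(dimethylamino)methyl]-3-methylcyclopentan-1-one (C2 epimers) | C=CC/C(C)=C\[C@@H](O[Si](C)(C)C(C)(C)C)[C@@]1(C)CCC(=O)C1CN(C)C | intermediate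
12 | trimethylammonium iodide of 11 | C=CC/C(C)=C\[C@@H](O[Si](C)(C)C(C)(C)C)[C@@]1(C)CCC(=O)C1C[N+](C)(C)C.[I-] | intermediate
13 | (3S)-3-[(1R,2Z)-1-{[tert-butyl(dimethyl)silyl]oxy}-3-methylhexa-2,5-dien-1-yl]-3-methyl-2-methylidenecyclopentan-1-one | C=CC/C(C)=C\[C@@H](O[Si](C)(C)C(C)(C)C)[C@@]1(C)CCC(=O)C1=C | intermediate
14 | (3aS,4R)-4-{[tert-butyl(dimethyl)silyl]oxy}-3a,6-dimethyl-3,3a,4,7-tetrahydroazulen-1(2H)-one | CC(C)(C)[Si](C)(C)O[C@@H]1C=C(C)CC=C2[C@]1(C)CCC2=O | intermediate
15 | C6 pinacol boronate of the saturated ketone (boron on C6 and hydrogen on C5 both α, trans ring fusion) | CC(C)(C)[Si](C)(C)O[C@@H]1C=C(C)C[C@H](B2OC(C)(C)C(C)(C)O2)[C@@H]3[C@]1(C)CCC3=O | intermediate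
16 | (3aS,4R,8S,8aS)-4-{[tert-butyl(dimethyl)silyl]oxy}-8-hydroxy-3a,6-dimethyl-3,3a,4,7,8,8a-hexahydroazulen-1(2H)-one | CC(C)(C)[Si](C)(C)O[C@@H]1C=C(C)C[C@H](O)[C@@H]2[C@]1(C)CCC2=O | intermediate
17 | (1R,3aS,4R,8S,8aS)-4-{[tert-butyl(dimethyl)silyl]oxy}-3a,6-dimethyl-1-(propan-2-yl)-1,2,3,3a,4,7,8,8a-octahydroazulene-1,8-diol | CC(C)(C)[Si](C)(C)O[C@@H]1C=C(C)C[C@H](O)[C@@H]2[C@]1(C)CC[C@@]2(O)C(C)C | intermediate
18 | (1R,3aS,4R,8S,8aS)-4-{[tert-butyl(dimethyl)silyl]oxy}-1-hydroxy-3a,6-dimethyl-1-(propan-2-yl)-1,2,3,3a,4,7,8,8a-octahydroazulen-8-yl 3-methylbutanoate | CC(C)(C)[Si](C)(C)O[C@@H]1C=C(C)C[C@H](OC(=O)CC(C)C)[C@@H]2[C@]1(C)CC[C@@]2(O)C(C)C | intermediate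
19 | (1R,3aS,4R,8S,8aS)-1,4-dihydroxy-3a,6-dimethyl-1-(propan-2-yl)-1,2,3,3a,4,7,8,8a-octahydroazulen-8-yl 3-methylbutanoate | O[C@@H]1C=C(C)C[C@H](OC(=O)CC(C)C)[C@@H]2[C@]1(C)CC[C@@]2(O)C(C)C | intermediate
20 | (1S,4R,5S,6S,8R,9S,10S)-8α,9α-epoxy-4β,10α-dihydroxy-6α-(3-methylbutanoyloxy) bicycle (remark locants) | O[C@@H]1[C@@H]2O[C@]2(C)C[C@H](OC(=O)CC(C)C)[C@@H]2[C@]1(C)CC[C@@]2(O)C(C)C | intermediate
21 | (1S,4R,5S,6S,8R,9S,10S)-10α-acetoxy-8α,9α-epoxy-4β-hydroxy-6α-(3-methylbutanoyloxy) bicycle (remark locants) | CC(=O)O[C@@H]1[C@@H]2O[C@]2(C)C[C@H](OC(=O)CC(C)C)[C@@H]2[C@]1(C)CC[C@@]2(O)C(C)C | target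

## Step count and risks

Total step count: 15. Longest linear sequence: 13 steps (steps 1 to 3 and 6 to 15, from 1). The branch from 6 (steps 4 and 5) joins at step 6 and runs 12 steps to the target.

Steps most likely to fail:

1. Step 9. The hindered, electron-poor exocyclic olefin next to the quaternary carbon may not enter the metathesis cycle, so that the terminal olefin only dimerises or migrates. The fallback sets out from 13: 1,2-reduction (NaBH4, CeCl3·7H2O, MeOH) should give the exo-methylene cyclopentanol F1, whose allylic-alcohol olefin is a far better metathesis partner. Ring closure with the second-generation Grubbs catalyst should then give the bicyclic dienol F2, and oxidation of this allylic alcohol (MnO2) comes back to 14.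

2. Step 10. Boron delivery to the wrong face of C6, or protonation of C5 from the β face, would give 6-epi or cis-fused material. The fallback sets out from 14: nucleophilic epoxidation (t-BuOOH, DBU) should attack C6 on the face away from the C1 methyl group and give the spiro α,β-epoxy ketone F3. Reductive opening of the Cα–O bond with SmI2 (THF/MeOH, −78 °C), with the samarium alkoxide at C6 directing protonation of C5 from the α face, comes back to 16.

3. Step 6. Reagent control at the neopentyl aldehyde may be too weak, giving a mixture of C10 epimers. The fallback runs the coupling without the chiral ligand and carries the mixture forward; it sets out from 19 (as a C10 epimer mixture). Oxidation of the allylic alcohol (MnO2) gives the enone F4, and oxazaborolidine-catalysed (Corey–Bakshi–Shibata) reduction with catecholborane, with the catalyst enantiomer chosen for the 10α-alcohol, comes back to 19.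

Further compounds
F1 | step 9 | (3S)-3-[(1R,2Z)-1-{[tert-butyl(dimethyl)silyl]oxy}-3-methylhexa-2,5-dien-1-yl]-3-methyl-2-methylidenecyclopentan-1-ol (carbinol epimers) | C=CC/C(C)=C\[C@@H](O[Si](C)(C)C(C)(C)C)[C@@]1(C)CCC(O)C1=C
F2 | step 9 | (3aS,4R)-4-{[tert-butyl(dimethyl)silyl]oxy}-3a,6-dimethyl-1,2,3,3a,4,7-hexahydroazulen-1-ol (carbinol epimers) | CC(C)(C)[Si](C)(C)O[C@@H]1C=C(C)CC=C2[C@]1(C)CCC2O
F3 | step 10 | 5α,6α-epoxide of 14 (spiro α,β-epoxy ketone, remark locants) | CC(C)(C)[Si](C)(C)O[C@@H]1C=C(C)C[C@@H]2O[C@]23[C@]1(C)CCC3=O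
F4 | step 6 | C10 ketone of 19 (4β-hydroxy-6α-(3-methylbutanoyloxy) 8-en-10-one, remark locants) | O=C1C=C(C)C[C@H](OC(=O)CC(C)C)[C@@H]2[C@]1(C)CC[C@@]2(O)C(C)C
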